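**Retrosynthetic overview**
1. Target 23 ⇐ C6 ketone 22 (hydride from the convex β face) ⇐ oxygen-bridged ether 21, by a 1,2-hydride shift from C6 to C5 that opens a C2–O–C5 bridge and gives H5 (β) and the free C2 hydroxyl together.
2. C8=C9 and the side chain come from a C9 ketone: C8 methylation, enol triflate, vinyl coupling, then B-alkyl Suzuki coupling with 4-bromobutenolide (butenolide ring bought). The C4 methyl comes from exo-face hydromethylation of the cycloadduct alkene.
3. Key disconnection: C1–C2 and C5–C10 by an intramolecular Diels–Alder reaction of a furan (IMDAF). The enabling feature: C2–C3–C4–C5 of ring A, with oxygen on C2 and C5 para to it, are the four carbons of a furan whose oxygen becomes the C2 hydroxyl, and C1=C10 is the alkene of an α-methyl enone whose carbonyl is C9 of ring B.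
4. Rings A and B form together in step 5 from a precursor whose only ring is the furan; the oxygen bridge is a temporary ring removed in step 13.
5. The furyl carbinol C6 (asymmetric transfer hydrogenation) is the only catalyst-made stereocentre; it sets C2, C5 and C10 in the cycloaddition, C4 follows from the bicycle, and C6 later hands its hydrogen to C5.

Key step: step 5

Remark: labdane numbering (C1–C20) is used; β is the face carrying the C10 methyl, α the opposite face; read this way the target is A/B-cis (H5 β), 2α,6α-dihydroxy, 4β-CH2OAc, (2R,4S,5S,6S,10S); diamide 2 and bromobutenolide 17 are taken as purchasable.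

**Route**

Step 1
Reactants: 1 furan-3-ylmethanol; 2 N1,N4-dimethoxy-N1,N4-dimethylbutanediamide
Product: 4 4-[3-(hydroxymethyl)furan-2-yl]-N-methoxy-N-methyl-4-oxobutanamide, via dilithio alkoxide 3 (not isolated)
Conditions: n-BuLi (2.2 equiv), THF, −78 → 0 °C; then add to 2 (2 equiv), −78 °C; aq. NH4Cl
Reagents that add atoms: none
Why: Alkoxide-directed ortho-lithiation puts lithium on furan C2 next to the CH2OLi group, and the Weinreb ketone synthesis stops at mono-addition because the tetrahedral chelate survives until work-up and 2 is in excess.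

Step 2
Reactants: 4 4-[3-(hydroxymethyl)furan-2-yl]-N-methoxy-N-methyl-4-oxobutanamide
Product: 5 (4S)-4-hydroxy-4-[3-(hydroxymethyl)furan-2-yl]-N-methoxy-N-methylbutanamide
Conditions: RuCl(p-cymene)[(S,S)-TsDPEN] (1 mol%), HCO2Na, H2O/CH2Cl2, 40 °C
Reagents that add atoms: none
Why: Noyori–Ikariya asymmetric transfer hydrogenation of a heteroaryl alkyl ketone, in which the (S,S) ligand should deliver hydride to the face giving the (S)-carbinol (C6) by the usual aryl/alkyl discrimination, and the neutral formate medium should spare the γ-hydroxy amide from lactonization.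

Step 3
Reactants: 5 (4S)-4-hydroxy-4-[3-(hydroxymethyl)furan-2-yl]-N-methoxy-N-methylbutanamide
Product: 7 (4S)-4-[3-(tert-butyldimethylsilyloxymethyl)furan-2-yl]-N-methoxy-N-methyl-4-(triisopropylsilyloxy)butanamide, via mono-TBS ether 6 (not isolated)
Conditions: TBSCl (1.05 equiv), imidazole, CH2Cl2, 0 °C; then 2,6-lutidine, TIPSOTf (1.5 equiv), 0 °C → rt
Reagents that add atoms: tert-butyldimethylsilyl chloride CC(C)(C)[Si](C)(C)Cl; triisopropylsilyl trifluoromethanesulfonate CC(C)[Si](OS(=O)(=O)C(F)(F)F)(C(C)C)C(C)C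
Why: The primary alcohol is silylated selectively by TBSCl and the hindered secondary carbinol is then capped by the more reactive silyl triflate, giving two silyl ethers that can be told apart later.

Step 4
Reactants: 7 (4S)-4-[3-(tert-butyldimethylsilyloxymethyl)furan-2-yl]-N-methoxy-N-methyl-4-(triisopropylsilyloxy)butanamide
Product: 8 (6S)-6-[3-(tert-butyldimethylsilyloxymethyl)furan-2-yl]-2-methyl-6-(triisopropylsilyloxy)hex-1-en-3-one
Conditions: CH2=C(CH3)MgBr (2.5 equiv), THF, −20 → 0 °C; aq. NH4Cl
Reagents that add atoms: isopropenylmagnesium bromide C=C(C)[Mg]Br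
Why: Weinreb ketone synthesis, which stops at the α-methyl enone because the magnesium chelate collapses only on work-up.

Step 5
Reactants: 8 (6S)-6-[3-(tert-butyldimethylsilyloxymethyl)furan-2-yl]-2-methyl-6-(triisopropylsilyloxy)hex-1-en-3-one
Product: 9 oxygen-bridged cycloadduct 10-(tert-butyldimethylsilyloxymethyl)-6-methyl-2-(triisopropylsilyloxy)-11-oxatricyclo[6.2.1.0(1,6)]undec-9-en-5-one (labdane terms: 2α,5α-epoxy; C3=C4; C9 ketone; 10β-methyl; 6α-OTIPS)
Conditions: MeAlCl2 (1.1 equiv), CH2Cl2, −78 °C; Et3N then aq. NaHCO3 at −78 °C; used at once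
Reagents that add atoms: none
Why: The Lewis acid-bound enone (carbonyl C9) and the furan should undergo a concerted, asynchronous [4+2] cycloaddition in which the free furan α-carbon (C2) bonds to the enone β-carbon C1 and the tether-bearing furan carbon (C5) bonds to the α-carbon C10. The closest known reaction type is the MeAlCl2-promoted intramolecular Diels–Alder reaction of 2-(5-oxoalk-6-enyl)furans at low temperature, which likewise closes a six-membered carbocycle next to the oxygen bridge. Ring A is closed by the cycloaddition itself as a 7-oxabicyclo[2.2.1]heptene (both new bonds lie in it), and ring B is closed as the six-membered tether ring by the C5–C10 bond (6-exo with respect to the enone alkene, fused mode). The four-atom tether enforces the exo-tether geometry, so the C10 methyl is endo and trans to the oxygen bridge that joins C2 and C5 on one face; the furan face is chosen by C6, whose OTIPS group takes the equatorial site of the chair-like tether because the other face would place it 1,3-diaxial to the C10 methyl and against the furan CH2OTBS group. The step needs π-facial selectivity (secured by the (S)-C6 centre), fused regiochemistry (secured by the short tether) and a favourable equilibrium (low temperature, Lewis acid complexation, immediate consumption of the alkene in step 6).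

Step 6
Reactants: 9 oxygen-bridged cycloadduct
Product: 11 bridged ketone (2α,5α-epoxy; 4α-methyl; 4β-CH2OTBS; 6α-OTIPS; 10β-methyl; C9 ketone), via sulfonyl hydrazide 10 (not isolated)
Conditions: preformed CH2=N–NHSO2(n-C8H17) (3 equiv), Fe(acac)3 (0.5 equiv), PhSiH3 (3 equiv), THF/MeOH, rt; then MeOH, 60 °C
Reagents that add atoms: formaldehyde N-(octane-1-sulfonyl)hydrazone C=NNS(=O)(=O)CCCCCCCC
Why: Iron-hydride hydrogen atom transfer (Mukaiyama-type hydromethylation of an unactivated trisubstituted alkene) puts H on C3 and the tertiary C4 radical adds to the hydrazone from the exo (α) face because the endo face is covered by the C10 methyl; loss of sulfinate and N2 on warming leaves the 4α-methyl group, and the cycloadduct can no longer revert.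

Step 7
Reactants: 11 bridged ketone
Product: 13 8-methyl bridged ketone (both C8 epimers; centre erased in step 8), via lithium enolate 12 (not isolated)
Conditions: LiN(i-Pr)2 (1.1 equiv), THF, −78 °C; MeI, −78 → −20 °C
Reagents that add atoms: iodomethane CI
Why: Enolate alkylation that is regiospecific because the C9 ketone can enolize only toward C8 (C10 is quaternary and has no β-hydrogen for elimination of the bridge oxygen).

Step 8
Reactants: 13 8-methyl bridged ketone
Product: 15 C9 enol triflate with C8=C9 (8-methyl), via potassium enolate 14 (not isolated)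
Conditions: KN(SiMe3)2 (1.3 equiv), THF, −78 °C; PhNTf2, −78 → 0 °C
Reagents that add atoms: N-phenylbis(trifluoromethanesulfonimide) O=S(=O)(N(c1ccccc1)S(=O)(=O)C(F)(F)F)C(F)(F)F
Why: Deprotonation at the only α-hydrogen (C8) and O-triflation fix the tetrasubstituted C8=C9 alkene of ring B without regiochemical ambiguity.

Step 9
Reactants: 15 C9 enol triflate
Product: 16 9-vinyl diene (C8=C9 and C11=C12)
Conditions: CH2=CH–B(pin) (1.5 equiv), PdCl2(dppf) (5 mol%), K3PO4, 1,4-dioxane/H2O, 80 °C
Reagents that add atoms: 4,4,5,5-tetramethyl-2-vinyl-1,3,2-dioxaborolane C=CB1OC(C)(C)C(C)(C)O1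
Why: Suzuki–Miyaura coupling of an enol triflate, a reaction class that tolerates fully substituted, hindered triflates.

Step 10
Reactants: 16 9-vinyl diene; 17 4-bromofuran-2(5H)-one
Product: 19 bridged butenolide (C9–CH2CH2–butenolide; 19-OTBS; 6α-OTIPS), via B-alkyl-9-BBN borane 18 (not isolated)
Conditions: 9-BBN (1.3 equiv), THF, 0 °C → rt; then 17, PdCl2(dppf) (5 mol%), AsPh3 (10 mol%), aq. K3PO4, DMF, rt
Reagents that add atoms: none
Why: 9-BBN should hydroborate only the monosubstituted vinyl terminus (boron on C12) and the B-alkyl Suzuki–Miyaura coupling with the 4-bromobutenolide then forms the C12–C13 bond.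

Step 11
Reactants: 19 bridged butenolide
Product: 20 C19 primary alcohol (6α-OTIPS retained)
Conditions: HF·pyridine, pyridine, THF, 0 °C
Reagents that add atoms: none
Why: Fluoride-mediated desilylation removes the primary TBS ether much faster than the hindered secondary TIPS ether.

Step 12
Reactants: 20 C19 primary alcohol
Product: 21 C19 acetate (2α,5α-epoxy; 6α-OTIPS)
Conditions: Ac2O, pyridine, DMAP (cat.), CH2Cl2, 0 °C → rt
Reagents that add atoms: acetic anhydride CC(=O)OC(C)=O
Why: Acylation of the only free hydroxyl, so the acetate is placed on C19 without any selectivity question.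

Step 13
Reactants: 21 C19 acetate
Product: 22 A/B-cis C6 ketone (2α-OH; H5 β; 19-OAc)
Conditions: BF3·OEt2 (3 equiv), CH2Cl2, −78 → −30 °C; cold aq. NaHCO3; used at once
Reagents that add atoms: none
Why: Proposed new method: BF3 binds the strained bridging oxygen and the tertiary C5–O bond ionizes with assistance from the anti-periplanar axial C6–H bond, whose 1,2-shift to C5 is driven by formation of the silyl-stabilized oxocarbenium ion at C6 (fluoride then removes the TIPS group), so that hydrogen enters C5 on the face opposite to the departing oxygen, C5 is inverted to the A/B-cis fusion and the bridge oxygen is left as the C2 hydroxyl; the closest known reaction types are the Lewis acid-induced 1,2-hydride shift of epoxy silyl ethers and of 5α,6α-epoxy steroids (to 5β 6-ketones) and the alkoxide-driven hydride shift that follows oxygen-bridge opening of amidofuran cycloadducts, none of which involves a 7-oxanorbornane carbinol ether.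

Step 14
Reactants: 22 A/B-cis C6 ketone
Product: 23 target, (2R,4S,5S,6S,10S)-19-acetoxy-2α,6α-dihydroxy-5β-labda-8,13-dien-15,16-olide
Conditions: LiAlH(Ot-Bu)3 (3 equiv), THF, −78 → −20 °C; Rochelle salt work-up
Reagents that add atoms: none
Why: Hydride should attack the C6 ketone of the cis-fused bicycle from the convex β face (the α face is blocked by the axial C1 methylene of ring A), giving the 6α alcohol, and this mild alkoxyaluminium hydride leaves acetate and butenolide untouched.

**Compound list**
1 | furan-3-ylmethanol | OCc1ccoc1 | starting material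
2 | N1,N4-dimethoxy-N1,N4-dimethylbutanediamide | CON(C)C(=O)CCC(=O)N(C)OC | starting material
3 | lithium (2-lithiofuran-3-yl)methanolate | [Li]OCc1ccoc1[Li] | intermediate
4 | 4-[3-(hydroxymethyl)furan-2-yl]-N-methoxy-N-methyl-4-oxobutanamide | CON(C)C(=O)CCC(=O)c1occc1CO | intermediate
5 | (4S)-4-hydroxy-4-[3-(hydroxymethyl)furan-2-yl]-N-methoxy-N-methylbutanamide | CON(C)C(=O)CC[C@H](O)c1occc1CO | intermediate
6 | (4S)-4-[3-(tert-butyldimethylsilyloxymethyl)furan-2-yl]-4-hydroxy-N-methoxy-N-methylbutanamide | CON(C)C(=O)CC[C@H](O)c1occc1CO[Si](C)(C)C(C)(C)C | intermediate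
7 | (4S)-4-[3-(tert-butyldimethylsilyloxymethyl)furan-2-yl]-N-methoxy-N-methyl-4-(triisopropylsilyloxy)butanamide | CON(C)C(=O)CC[C@H](O[Si](C(C)C)(C(C)C)C(C)C)c1occc1CO[Si](C)(C)C(C)(C)C | intermediate
8 | (6S)-6-[3-(tert-butyldimethylsilyloxymethyl)furan-2-yl]-2-methyl-6-(triisopropylsilyloxy)hex-1-en-3-one | C=C(C)C(=O)CC[C@H](O[Si](C(C)C)(C(C)C)C(C)C)c1occc1CO[Si](C)(C)C(C)(C)C | intermediate
9 | cycloadduct, 10-(tert-butyldimethylsilyloxymethyl)-6-methyl-2-(triisopropylsilyloxy)-11-oxatricyclo[6.2.1.0(1,6)]undec-9-en-5-one (2α,5α-epoxy; 10β-methyl; 6α-OTIPS) | CC(C)(C)[Si](C)(C)OCC1=C[C@H]2C[C@]3(C)C(=O)CC[C@H](O[Si](C(C)C)(C(C)C)C(C)C)[C@@]13O2 | intermediate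
10 | sulfonyl hydrazide (as 11, with 4α-CH2NHNHSO2-octyl in place of 4α-methyl) | CC(C)(C)[Si](C)(C)OC[C@@]1(CNNS(=O)(=O)CCCCCCCC)C[C@H]2C[C@]3(C)C(=O)CC[C@H](O[Si](C(C)C)(C(C)C)C(C)C)[C@@]13O2 | intermediate
11 | bridged ketone (2α,5α-epoxy; 4α-methyl; 4β-CH2OTBS; 6α-OTIPS; 10β-methyl; C9 ketone) | CC(C)(C)[Si](C)(C)OC[C@@]1(C)C[C@H]2C[C@]3(C)C(=O)CC[C@H](O[Si](C(C)C)(C(C)C)C(C)C)[C@@]13O2 | intermediate
12 | lithium C8(9)-enolate of 11 | CC(C)(C)[Si](C)(C)OC[C@@]1(C)C[C@H]2C[C@]3(C)C(O[Li])=CC[C@H](O[Si](C(C)C)(C(C)C)C(C)C)[C@@]13O2 | intermediate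
13 | 8-methyl bridged ketone (C8 epimers) | CC(C)(C)[Si](C)(C)OC[C@@]1(C)C[C@H]2C[C@]3(C)C(=O)C(C)C[C@H](O[Si](C(C)C)(C(C)C)C(C)C)[C@@]13O2 | intermediate
14 | potassium C8(9)-enolate of 13 | CC(C)(C)[Si](C)(C)OC[C@@]1(C)C[C@H]2C[C@]3(C)C(O[K])=C(C)C[C@H](O[Si](C(C)C)(C(C)C)C(C)C)[C@@]13O2 | intermediate
15 | C9 enol triflate (C8=C9; 8-methyl) | CC(C)(C)[Si](C)(C)OC[C@@]1(C)C[C@H]2C[C@]3(C)C(OS(=O)(=O)C(F)(F)F)=C(C)C[C@H](O[Si](C(C)C)(C(C)C)C(C)C)[C@@]13O2 | intermediate
16 | 9-vinyl diene | CC(C)(C)[Si](C)(C)OC[C@@]1(C)C[C@H]2C[C@]3(C)C(C=C)=C(C)C[C@H](O[Si](C(C)C)(C(C)C)C(C)C)[C@@]13O2 | intermediate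
17 | 4-bromofuran-2(5H)-one | O=C1OCC(Br)=C1 | starting material
18 | B-alkyl-9-BBN borane (boron on C12) | CC(C)(C)[Si](C)(C)OC[C@@]1(C)C[C@H]2C[C@]3(C)C(CCB4C5CCCC4CCC5)=C(C)C[C@H](O[Si](C(C)C)(C(C)C)C(C)C)[C@@]13O2 | intermediate
19 | bridged butenolide (19-OTBS; 6α-OTIPS) | CC(C)(C)[Si](C)(C)OC[C@@]1(C)C[C@H]2C[C@]3(C)C(CCC4=CC(=O)OC4)=C(C)C[C@H](O[Si](C(C)C)(C(C)C)C(C)C)[C@@]13O2 | intermediate
20 | C19 primary alcohol (6α-OTIPS) | OC[C@@]1(C)C[C@H]2C[C@]3(C)C(CCC4=CC(=O)OC4)=C(C)C[C@H](O[Si](C(C)C)(C(C)C)C(C)C)[C@@]13O2 | intermediate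
21 | C19 acetate (2α,5α-epoxy; 6α-OTIPS) | CC(=O)OC[C@@]1(C)C[C@H]2C[C@]3(C)C(CCC4=CC(=O)OC4)=C(C)C[C@H](O[Si](C(C)C)(C(C)C)C(C)C)[C@@]13O2 | intermediate
22 | A/B-cis C6 ketone (2α-OH; H5 β; 19-OAc) | CC(=O)OC[C@@]1(C)C[C@H](O)C[C@]2(C)C(CCC3=CC(=O)OC3)=C(C)CC(=O)[C@H]12 | intermediate
23 | (2R,4S,5S,6S,10S)-19-acetoxy-2α,6α-dihydroxy-5β-labda-8,13-dien-15,16-olide | CC(=O)OC[C@@]1(C)C[C@H](O)C[C@]2(C)C(CCC3=CC(=O)OC3)=C(C)C[C@H](O)[C@H]12 | target

**Step count and risks**
Total steps: 14. Longest linear sequence: 14 (from furan-3-ylmethanol).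

Steps most likely to fail:

1. Step 13 (Proposed new method). Ionization at C5 may not be followed by the hydride shift: a methyl or acyloxymethyl 1,2-shift, acetate participation, proton loss, or epimerization at C5 and conjugation of the β,γ-unsaturated ketone could intervene.

2. Step 5. The cycloaddition equilibrium may lie on the side of 8, or the Lewis acid may ionize the furfuryl silyl ether. The fallback sets out from 8 and uses the halogen effect instead of Lewis acid activation. NBS in DMF at −20 °C would brominate the free furan α-position to give the 5-bromofuran enone F1. Halofurans of this kind cyclize thermally and more exergonically (toluene, 80–110 °C, no Lewis acid), which should give the bridgehead bromide adduct F2. Bu3SnH/AIBN would then remove the bridgehead bromine and come back to the route at 9.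

3. Step 6. Capture of the hindered tertiary C4 radical may be slow (plain reduction of the alkene), or the adduct may revert before the alkene is consumed. The fallback sets out from 9 and builds the methyl group by a two-electron route. Simmons–Smith cyclopropanation (Et2Zn, CH2I2, CH2Cl2, 0 °C) on the exo face would give the exo cyclopropane F3. Hydrogenolysis (H2, PtO2, AcOH) of its less hindered C3–CH2 bond would come back to the route at 11.

Further compounds
F1 | step 5 | (6S)-6-[5-bromo-3-(tert-butyldimethylsilyloxymethyl)furan-2-yl]-2-methyl-6-(triisopropylsilyloxy)hex-1-en-3-one | C=C(C)C(=O)CC[C@H](O[Si](C(C)C)(C(C)C)C(C)C)c1oc(Br)cc1CO[Si](C)(C)C(C)(C)C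
F2 | step 5 | C2 bridgehead bromide of cycloadduct 9 | CC(C)(C)[Si](C)(C)OCC1=C[C@@]2(Br)C[C@]3(C)C(=O)CC[C@H](O[Si](C(C)C)(C(C)C)C(C)C)[C@@]13O2
F3 | step 6 | exo (α) C3–C4 cyclopropane of cycloadduct 9 | CC(C)(C)[Si](C)(C)OC[C@@]1(C5)[C@H]5[C@H]2C[C@]3(C)C(=O)CC[C@H](O[Si](C(C)C)(C(C)C)C(C)C)[C@@]13O2
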